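**Retrosynthetic overview**
1. Target ⇐ desilylation and C1 oxidation ⇐ ten-membered ring closed last by a Nozaki–Hiyama–Kishi macrocyclization (C1–C10) of iodo-aldehyde 30.
2. Seco compound ⇐ chromium-mediated 2-(alkoxycarbonyl)allylation (C7–C8) joining bromomethyl butenolide 14 (C1–C7, C11–C13) with α-angeloyloxy aldehyde 26 (C8–C10, C14); this step sets C7 and C8 and unveils the α-methylene lactone.
3. 14 ⇐ butenolide by ring-closing metathesis ⇐ Shi epoxidation ⇐ alkenyllithium opening of (R)-epichlorohydrin (C6). 26 ⇐ D-mannitol (C9), alkyne homologation, Markovnikov hydrostannation/iodination, angeloylation.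
4. Ring order: oxirane (step 5) → five-membered lactone ring (step 8, becoming the α-methylene-γ-lactone in step 16) → ten-membered carbocycle (step 20).

Assumption and labels (one line): the D-fructose-derived Shi ketone, Cp2Zr(H)Cl, the Ohira–Bestmann reagent and Mo(CO)3(CNtBu)3 are bought; labels are C1 ketone carbon, C2, C3/C4 oxirane carbons (C4 bears the methyl), C5, C6 lactone O–CH, C7 ring-fusion CH, C8 carbinol, C9 angelate carbon, C10 methylidene carbon, C11/C12 lactone α-carbon/carbonyl; the target is 3R,4R,6R,7R,8R,9S in these labels.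

**Step 1**
Reactants: 1 pent-3-yn-1-ol
Product: 2 1-methoxy-4-[(pent-3-yn-1-yloxy)methyl]benzene
Conditions: NaH, 4-methoxybenzyl chloride, Bu4NI (cat.), THF/DMF, 0 °C to rt
Reagents that add atoms: 4-methoxybenzyl chloride, COc1ccc(CCl)cc1
Why: Williamson etherification installs a PMB ether that survives the organometallic, epoxidation, metathesis and chromium steps and is removed oxidatively at step 18.

**Step 2**
Reactants: 2 1-methoxy-4-[(pent-3-yn-1-yloxy)methyl]benzene
Product: 4 1-({[(3E)-4-iodopent-3-en-1-yl]oxy}methyl)-4-methoxybenzene, via alkenylzirconocene 3 (not isolated)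
Conditions: Cp2Zr(H)Cl (2.2 equiv), THF, 50 °C; then I2, 0 °C
Reagents that add atoms: iodine, II
Why: Syn-hydrozirconation with excess reagent equilibrates zirconium to the less hindered methyl-bearing carbon, and iodinolysis with retention gives the (E)-2-iodoalkene (hydrozirconation–iodination).

**Step 3**
Reactants: 4 1-({[(3E)-4-iodopent-3-en-1-yl]oxy}methyl)-4-methoxybenzene; 5 (R)-epichlorohydrin
Product: 7 (2R,4E)-1-chloro-7-[(4-methoxybenzyl)oxy]-4-methylhept-4-en-2-ol, via alkenyllithium 6 (not isolated)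
Conditions: t-BuLi (2 equiv), Et2O, −78 °C; then BF3·OEt2 and 5, −78 °C; aqueous work-up
Reagents that add atoms: none
Why: Iodine–lithium exchange with retention of alkene geometry is followed by BF3-promoted SN2 opening of the oxirane at its CH2 terminus, so the stereocentre of 5 (future C6) is untouched.

**Step 4**
Reactants: 7 (2R,4E)-1-chloro-7-[(4-methoxybenzyl)oxy]-4-methylhept-4-en-2-ol
Product: 9 (3R,5E)-8-[(4-methoxybenzyl)oxy]-5-methylocta-1,5-dien-3-ol, via terminal epoxide 8 (not isolated)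
Conditions: Me3S+ I− (5 equiv), n-BuLi (4.8 equiv), THF, −10 °C to rt
Reagents that add atoms: trimethylsulfonium iodide, C[S+](C)C.[I-]
Why: Base closes the chlorohydrin to the epoxide with the C6–O bond intact, and dimethylsulfonium methylide opens it at CH2 and eliminates to the one-carbon-homologated allylic alcohol (sulfur-ylide epoxide-to-allylic-alcohol homologation).

**Step 5**
Reactants: 9 (3R,5E)-8-[(4-methoxybenzyl)oxy]-5-methylocta-1,5-dien-3-ol
Product: 10 (2R)-1-[(2R,3R)-3-{2-[(4-methoxybenzyl)oxy]ethyl}-2-methyloxiran-2-yl]but-3-en-2-ol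
Conditions: D-fructose-derived Shi ketone (30 mol%), KHSO5 (Oxone), K2CO3, Bu4NHSO4, MeCN/dimethoxymethane/aq. borate buffer (pH 10.5), 0 °C
Reagents that add atoms: potassium peroxymonosulfate KHSO5, [K+].[O-]S(=O)(=O)OO
Why: Shi asymmetric epoxidation (chiral dioxirane, spiro transition state) attacks only the electron-rich trisubstituted E-alkene and sets the (R,R)-oxirane (C3, C4) under catalyst control, leaving the terminal vinyl group alone.

**Step 6**
Reactants: 11 2-(bromomethyl)prop-2-enoic acid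
Product: 12 2-(bromomethyl)prop-2-enoyl chloride
Conditions: (COCl)2, DMF (cat.), CH2Cl2, 0 °C to rt; concentrate
Reagents that add atoms: oxalyl chloride, ClC(=O)C(=O)Cl
Why: Vilsmeier-type acid chloride formation gives an acylating agent that needs no nucleophilic amine catalyst, which would attack the allylic bromide.

**Step 7**
Reactants: 10 (2R)-1-[(2R,3R)-3-{2-[(4-methoxybenzyl)oxy]ethyl}-2-methyloxiran-2-yl]but-3-en-2-ol; 12 2-(bromomethyl)prop-2-enoyl chloride
Product: 13 (2R)-1-[(2R,3R)-3-{2-[(4-methoxybenzyl)oxy]ethyl}-2-methyloxiran-2-yl]but-3-en-2-yl 2-(bromomethyl)prop-2-enoate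
Conditions: 2,6-lutidine, CH2Cl2, −20 to 0 °C
Reagents that add atoms: none
Why: O-acylation with a hindered, non-nucleophilic base avoids SN2′ attack on the allylic bromide and acid-induced oxirane opening, and leaves C6 untouched.

**Step 8**
Reactants: 13 (2R)-1-[(2R,3R)-3-{2-[(4-methoxybenzyl)oxy]ethyl}-2-methyloxiran-2-yl]but-3-en-2-yl 2-(bromomethyl)prop-2-enoate
Product: 14 (5R)-3-(bromomethyl)-5-{[(2R,3R)-3-{2-[(4-methoxybenzyl)oxy]ethyl}-2-methyloxiran-2-yl]methyl}furan-2(5H)-one
Conditions: second-generation Hoveyda–Grubbs catalyst (10 mol%), toluene, 80 °C, argon sparge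
Reagents that add atoms: none
Why: Ring-closing metathesis of the vinyl carbinol ester with the 1,1-disubstituted acrylate closes the five-membered butenolide with loss of ethylene, and the phosphine-free catalyst tolerates the allylic bromide.

**Step 9**
Reactants: 15 1,2:5,6-di-O-isopropylidene-D-mannitol
Product: 17 (S)-4-ethynyl-2,2-dimethyl-1,3-dioxolane, via (R)-glyceraldehyde acetonide 16 (not isolated)
Conditions: NaIO4, CH2Cl2/aq. NaHCO3, rt; crude aldehyde then dimethyl (1-diazo-2-oxopropyl)phosphonate, K2CO3, MeOH, 0 °C to rt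
Reagents that add atoms: dimethyl (1-diazo-2-oxopropyl)phosphonate, CC(=O)C(=[N+]=[N-])P(=O)(OC)OC
Why: Periodate glycol cleavage followed by Ohira–Bestmann (Seyferth–Gilbert) homologation gives the alkyne, with the stereocentre (future C9) taken from D-mannitol.

**Step 10**
Reactants: 17 (S)-4-ethynyl-2,2-dimethyl-1,3-dioxolane
Product: 19 (R)-4-(1-iodoethenyl)-2,2-dimethyl-1,3-dioxolane, via α-stannylalkene 18 (not isolated)
Conditions: Bu3SnH, Mo(CO)3(CNtBu)3 (3 mol%), hydroquinone (cat.), THF, 55 °C; then I2, CH2Cl2, 0 °C; KF work-up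
Reagents that add atoms: iodine, II
Why: Molybdenum-catalysed hydrostannation of the propargylic acetal is Markovnikov (α) selective, and iododestannylation with retention gives the 2-iodo-1-alkene.

**Step 11**
Reactants: 19 (R)-4-(1-iodoethenyl)-2,2-dimethyl-1,3-dioxolane
Product: 20 (2R)-3-iodobut-3-ene-1,2-diol
Conditions: 80% aq. AcOH, 40 °C
Reagents that add atoms: none
Why: Acid-catalysed acetal hydrolysis frees the diol without touching the alkenyl iodide or the stereocentre.

**Step 12**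
Reactants: 20 (2R)-3-iodobut-3-ene-1,2-diol
Product: 21 (2R)-1-[(tert-butyldimethylsilyl)oxy]-3-iodobut-3-en-2-ol
Conditions: tert-butyldimethylsilyl chloride (1.05 equiv), imidazole, CH2Cl2, −20 to 0 °C
Reagents that add atoms: tert-butyldimethylsilyl chloride, CC(C)(C)[Si](C)(C)Cl
Why: Sterically controlled silylation protects the primary hydroxyl and leaves the secondary allylic hydroxyl free for acylation.

**Step 13**
Reactants: 21 (2R)-1-[(tert-butyldimethylsilyl)oxy]-3-iodobut-3-en-2-ol; 22 angelic acid [(2Z)-2-methylbut-2-enoic acid]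
Product: 24 (2R)-1-[(tert-butyldimethylsilyl)oxy]-3-iodobut-3-en-2-yl (2Z)-2-methylbut-2-enoate, via mixed anhydride 23 (not isolated)
Conditions: 22, 2,4,6-trichlorobenzoyl chloride, Et3N, toluene, rt; then 21, toluene, 80 °C (no DMAP)
Reagents that add atoms: none
Why: Yamaguchi-type esterification through the mixed anhydride without a nucleophilic catalyst acylates the alcohol while avoiding addition–elimination isomerisation of the Z-angelate to the tiglate.

**Step 14**
Reactants: 24 (2R)-1-[(tert-butyldimethylsilyl)oxy]-3-iodobut-3-en-2-yl (2Z)-2-methylbut-2-enoate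
Product: 25 (2R)-1-hydroxy-3-iodobut-3-en-2-yl (2Z)-2-methylbut-2-enoate
Conditions: HF·pyridine, pyridine, THF, 0 °C to rt
Reagents that add atoms: none
Why: Fluoride desilylation under slightly acidic, non-basic conditions removes the primary silyl ether without 1,2-acyl migration.

**Step 15**
Reactants: 25 (2R)-1-hydroxy-3-iodobut-3-en-2-yl (2Z)-2-methylbut-2-enoate
Product: 26 (2R)-3-iodo-1-oxobut-3-en-2-yl (2Z)-2-methylbut-2-enoate
Conditions: Dess–Martin periodinane, NaHCO3, CH2Cl2, 0 °C; filtered and used at once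
Reagents that add atoms: none
Why: Buffered Dess–Martin oxidation gives the α-acyloxy aldehyde under neutral conditions, and immediate use limits epimerisation or conjugation of the allylic α-centre.

**Step 16**
Reactants: 14 (5R)-3-(bromomethyl)-5-{[(2R,3R)-3-{2-[(4-methoxybenzyl)oxy]ethyl}-2-methyloxiran-2-yl]methyl}furan-2(5H)-one; 26 (2R)-3-iodo-1-oxobut-3-en-2-yl (2Z)-2-methylbut-2-enoate
Product: 27 (1R,2R)-1-hydroxy-3-iodo-1-[(2R,3R)-2-{[(2R,3R)-3-{2-[(4-methoxybenzyl)oxy]ethyl}-2-methyloxiran-2-yl]methyl}-4-methylidene-5-oxooxolan-3-yl]but-3-en-2-yl (2Z)-2-methylbut-2-enoate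
Conditions: CrCl2 (4 equiv, nickel-free), THF, 0 °C to rt; aqueous work-up
Reagents that add atoms: none
Why: In this chromium-mediated Barbier-type 2-(alkoxycarbonyl)allylation the allylchromium reacts at the ring γ-carbon anti to the C6 substituent (C7, trans lactone), through a chair transition state of the ring-locked E-allyl unit (C7/C8 anti) and in the Felkin–Anh sense relative to C9 (C8/C9 anti), a matched case, while the alkenyl iodide is inert without nickel.

**Step 17**
Reactants: 27 (the C8 alcohol from step 16)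
Product: 28 C8 triethylsilyl ether of 27 (all configurations as in 27)
Conditions: triethylsilyl chloride, imidazole, DMF, 0 °C to rt
Reagents that add atoms: triethylsilyl chloride, CC[Si](Cl)(CC)CC
Why: Mild silylation masks the C8 hydroxyl against the two later oxidations, acyl migration and translactonisation without the silyl triflate conditions that would open the oxirane.

**Step 18**
Reactants: 28 C8 triethylsilyl ether of 27
Product: 29 primary C1 alcohol (PMB ether of 28 cleaved, all else unchanged)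
Conditions: DDQ, CH2Cl2/pH 7 phosphate buffer, 0 °C
Reagents that add atoms: none
Why: Oxidative PMB cleavage under buffered neutral conditions spares the silyl ether, oxirane, angelate, alkenyl iodide and methylene lactone, and the buffer prevents acid-promoted cyclisation of the 3,4-epoxy alcohol.

**Step 19**
Reactants: 29 primary C1 alcohol
Product: 30 C1 aldehyde (β,γ-epoxy aldehyde, all else as in 29)
Conditions: Dess–Martin periodinane, NaHCO3, CH2Cl2, 0 °C; used at once
Reagents that add atoms: none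
Why: Buffered Dess–Martin oxidation reaches the aldehyde without the base that would eliminate the β,γ-epoxide.

**Step 20**
Reactants: 30 C1 aldehyde
Product: 31 macrocyclic allylic alcohol (ten-membered ring, C1 carbinol as both epimers, C8 triethylsilyl ether)
Conditions: CrCl2 (10 equiv), NiCl2 (1 mol% of Cr), DMSO/THF 3:1, rt, 2 mM, slow addition
Reagents that add atoms: none
Why: In this Nozaki–Hiyama–Kishi macrocyclization zerovalent nickel inserts into the C–I bond, transmetalation gives the alkenyl species of trivalent chromium, and this adds to the aldehyde at high dilution to close C1–C10; the C1 configuration is irrelevant because it is oxidised next.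

**Step 21**
Reactants: 31 macrocyclic allylic alcohol
Product: 32 8-O-triethylsilyl ether of the target
Conditions: Dess–Martin periodinane, NaHCO3, CH2Cl2, 0 °C
Reagents that add atoms: none
Why: Dess–Martin oxidation converges both C1 epimers to the α-methylene ketone under non-basic conditions that leave the β,γ-epoxy ketone intact.

**Step 22**
Reactants: 32 8-O-triethylsilyl ether of the target
Product: 33 target CNP0348992.5
Conditions: HF·pyridine, pyridine, THF, 0 °C
Reagents that add atoms: none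
Why: Buffered fluoride desilylation frees the C8 hydroxyl without base, so angelate migration, translactonisation and epoxide elimination are avoided.

**Compound list**
1 | pent-3-yn-1-ol | CC#CCCO | starting material
2 | 1-methoxy-4-[(pent-3-yn-1-yloxy)methyl]benzene | CC#CCCOCc1ccc(OC)cc1 | intermediate
3 | chlorobis(cyclopentadienyl)[(2E)-5-(4-methoxybenzyloxy)pent-2-en-2-yl]zirconium | C/C(=C\CCOCc1ccc(OC)cc1)[Zr](Cl)(C1C=CC=C1)C1C=CC=C1 | intermediate
4 | 1-({[(3E)-4-iodopent-3-en-1-yl]oxy}methyl)-4-methoxybenzene | C/C(I)=C\CCOCc1ccc(OC)cc1 | intermediate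
5 | (R)-epichlorohydrin, (2R)-2-(chloromethyl)oxirane | ClC[C@H]1CO1 | starting material
6 | (2Z)-5-(4-methoxybenzyloxy)pent-2-en-2-yllithium | C/C([Li])=C\CCOCc1ccc(OC)cc1 | intermediate
7 | (2R,4E)-1-chloro-7-[(4-methoxybenzyl)oxy]-4-methylhept-4-en-2-ol | O[C@@H](CCl)C/C(C)=C/CCOCc1ccc(OC)cc1 | intermediate
8 | (2R)-2-{(2E)-5-[(4-methoxybenzyl)oxy]-2-methylpent-2-en-1-yl}oxirane | C1O[C@@H]1C/C(C)=C/CCOCc1ccc(OC)cc1 | intermediate
9 | (3R,5E)-8-[(4-methoxybenzyl)oxy]-5-methylocta-1,5-dien-3-ol | O[C@@H](C=C)C/C(C)=C/CCOCc1ccc(OC)cc1 | intermediate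
10 | (2R)-1-[(2R,3R)-3-{2-[(4-methoxybenzyl)oxy]ethyl}-2-methyloxiran-2-yl]but-3-en-2-ol | O[C@@H](C=C)C[C@@]1(C)O[C@@H]1CCOCc1ccc(OC)cc1 | intermediate
11 | 2-(bromomethyl)prop-2-enoic acid | OC(=O)C(=C)CBr | starting material
12 | 2-(bromomethyl)prop-2-enoyl chloride | ClC(=O)C(=C)CBr | intermediate
13 | (2R)-1-[(2R,3R)-3-{2-[(4-methoxybenzyl)oxy]ethyl}-2-methyloxiran-2-yl]but-3-en-2-yl 2-(bromomethyl)prop-2-enoate | C=C(CBr)C(=O)O[C@@H](C=C)C[C@@]1(C)O[C@@H]1CCOCc1ccc(OC)cc1 | intermediate
14 | (5R)-3-(bromomethyl)-5-{[(2R,3R)-3-{2-[(4-methoxybenzyl)oxy]ethyl}-2-methyloxiran-2-yl]methyl}furan-2(5H)-one | O=C1O[C@@H](C=C1CBr)C[C@@]2(C)O[C@@H]2CCOCc3ccc(OC)cc3 | intermediate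
15 | 1,2:5,6-di-O-isopropylidene-D-mannitol | C1[C@H]([C@H]([C@@H]([C@H]2COC(C)(C)O2)O)O)OC(C)(C)O1 | starting material
16 | (R)-2,2-dimethyl-1,3-dioxolane-4-carbaldehyde | O=C[C@H]1COC(C)(C)O1 | intermediate
17 | (S)-4-ethynyl-2,2-dimethyl-1,3-dioxolane | C#C[C@H]1COC(C)(C)O1 | intermediate
18 | (R)-2,2-dimethyl-4-[1-(tributylstannyl)ethenyl]-1,3-dioxolane | C=C([Sn](CCCC)(CCCC)CCCC)[C@H]1COC(C)(C)O1 | intermediate
19 | (R)-4-(1-iodoethenyl)-2,2-dimethyl-1,3-dioxolane | C=C(I)[C@H]1COC(C)(C)O1 | intermediate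
20 | (2R)-3-iodobut-3-ene-1,2-diol | C=C(I)[C@H](O)CO | intermediate
21 | (2R)-1-[(tert-butyldimethylsilyl)oxy]-3-iodobut-3-en-2-ol | C=C(I)[C@H](O)CO[Si](C)(C)C(C)(C)C | intermediate
22 | angelic acid, (2Z)-2-methylbut-2-enoic acid | C/C=C(/C)C(=O)O | starting material
23 | (2Z)-2-methylbut-2-enoic 2,4,6-trichlorobenzoic anhydride | C/C=C(/C)C(=O)OC(=O)c1c(Cl)cc(Cl)cc1Cl | intermediate
24 | (2R)-1-[(tert-butyldimethylsilyl)oxy]-3-iodobut-3-en-2-yl (2Z)-2-methylbut-2-enoate | C=C(I)[C@H](OC(=O)/C(C)=C\C)CO[Si](C)(C)C(C)(C)C | intermediate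
25 | (2R)-1-hydroxy-3-iodobut-3-en-2-yl (2Z)-2-methylbut-2-enoate | C=C(I)[C@H](OC(=O)/C(C)=C\C)CO | intermediate
26 | (2R)-3-iodo-1-oxobut-3-en-2-yl (2Z)-2-methylbut-2-enoate | C=C(I)[C@H](OC(=O)/C(C)=C\C)C=O | intermediate
27 | (1R,2R)-1-hydroxy-3-iodo-1-[(2R,3R)-2-{[(2R,3R)-3-{2-[(4-methoxybenzyl)oxy]ethyl}-2-methyloxiran-2-yl]methyl}-4-methylidene-5-oxooxolan-3-yl]but-3-en-2-yl (2Z)-2-methylbut-2-enoate | C=C1C(=O)O[C@H](C[C@@]2(C)O[C@@H]2CCOCc3ccc(OC)cc3)[C@H]1[C@@H](O)[C@@H](OC(=O)/C(C)=C\C)C(I)=C | intermediate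
28 | C8 triethylsilyl ether of 27 (same configurations) | C=C1C(=O)O[C@H](C[C@@]2(C)O[C@@H]2CCOCc3ccc(OC)cc3)[C@H]1[C@@H](O[Si](CC)(CC)CC)[C@@H](OC(=O)/C(C)=C\C)C(I)=C | intermediate
29 | primary C1 alcohol (28 without the PMB group) | C=C1C(=O)O[C@H](C[C@@]2(C)O[C@@H]2CCO)[C@H]1[C@@H](O[Si](CC)(CC)CC)[C@@H](OC(=O)/C(C)=C\C)C(I)=C | intermediate
30 | C1 aldehyde (β,γ-epoxy aldehyde from 29) | C=C1C(=O)O[C@H](C[C@@]2(C)O[C@@H]2CC=O)[C@H]1[C@@H](O[Si](CC)(CC)CC)[C@@H](OC(=O)/C(C)=C\C)C(I)=C | intermediate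
31 | macrocyclic C1 allylic alcohol (both C1 epimers), 8-O-triethylsilyl ether, 9-angelate, 3,4-epoxide, 12,6-lactone | C=C1C(=O)O[C@@H]2C[C@@]3(C)O[C@@H]3CC(O)C(=C)[C@H](OC(=O)/C(C)=C\C)[C@H](O[Si](CC)(CC)CC)[C@@H]12 | intermediate
32 | 8-O-triethylsilyl ether of the target | C=C1C(=O)O[C@@H]2C[C@@]3(C)O[C@@H]3CC(=O)C(=C)[C@H](OC(=O)/C(C)=C\C)[C@H](O[Si](CC)(CC)CC)[C@@H]12 | intermediate
33 | target CNP0348992.5: (3R,4R,6R,7R,8R,9S)-9-angeloyloxy-3,4-epoxy-8-hydroxy-1-oxogermacra-10(14),11(13)-dien-12,6-olide | C=C1C(=O)O[C@@H]2C[C@@]3(C)O[C@@H]3CC(=O)C(=C)[C@H](OC(=O)/C(C)=C\C)[C@H](O)[C@@H]12 | target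

**Step count and risks**
Total steps: 22. Longest linear sequence: 14 (steps 1–5, 7, 8, 16–22; the branch 9–15 then 16–22 is also 14). Step 6 is a one-step side branch.

Step 20 (ring closure). The ten-membered ring is strained, the β,γ-epoxy aldehyde 30 is fragile, and the alkenylchromium sits next to the allylic angelate, which could be lost by β-elimination. The fallback sets out from 29 and comes back at 32. Pd(PPh3)4 and Me3SnSnMe3 in toluene at 80 °C exchange iodine for tin to give the alkenylstannane alcohol F1. Dess–Martin oxidation gives the stannyl aldehyde F2, and NaClO2/NaH2PO4/2-methylbut-2-ene gives the stannyl carboxylic acid F3. 1-Chloro-N,N,2-trimethylprop-1-en-1-amine converts this under neutral conditions into the stannyl acid chloride F4. Slow addition of F4 to Pd2(dba)3/tri(2-furyl)phosphine in THF at 2 mM closes the ring by an intramolecular Stille acylation. This gives enone 32 directly, with no alkenylchromium, no epoxy aldehyde and no epoxy alcohol 31.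

Step 16 (fragment union). Aldehyde 26 can epimerise or conjugate, and three stereochemical elements must cooperate. The fallback sets out from 14 and comes back at 27. B2pin2, Pd2(dba)3 and KOAc in toluene at 50 °C convert the allylic bromide, through the π-allyl complex, into the allylboronate 3-[(pinacolatoboryl)methyl]butenolide F5. This isolable reagent is heated with 26 in toluene at 40–60 °C without any metal reductant. Allylboration through the same closed chair transition state, followed by mild hydrolysis of the borate, gives 27.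

Step 8 (metathesis in the presence of an allylic bromide). The catalyst may be consumed by the bromide, or the electron-poor 1,1-disubstituted alkene may not engage. The fallback sets out from 10 and comes back at 14. DCC/DMAP esterification of 10 with 2-{[(tert-butyldimethylsilyl)oxy]methyl}prop-2-enoic acid gives the silyloxymethyl acrylate ester F6. Ring-closing metathesis with second-generation Grubbs catalyst in CH2Cl2 at 40 °C gives the silyloxymethyl butenolide F7. HF·pyridine frees the hydroxymethyl butenolide F8. CBr4/PPh3 with 2,6-lutidine at 0 °C then installs the bromide to give 14, so the bromide is introduced only after the ring is made.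

**Further compounds**
F1 | step 20 | trimethylstannyl analogue of 29 (SnMe3 in place of I, C1 primary alcohol) | C=C1C(=O)O[C@H](C[C@@]2(C)O[C@@H]2CCO)[C@H]1[C@@H](O[Si](CC)(CC)CC)[C@@H](OC(=O)/C(C)=C\C)C([Sn](C)(C)C)=C
F2 | step 20 | stannyl aldehyde (C1 aldehyde of F1) | C=C1C(=O)O[C@H](C[C@@]2(C)O[C@@H]2CC=O)[C@H]1[C@@H](O[Si](CC)(CC)CC)[C@@H](OC(=O)/C(C)=C\C)C([Sn](C)(C)C)=C
F3 | step 20 | stannyl carboxylic acid (C1 acid) | C=C1C(=O)O[C@H](C[C@@]2(C)O[C@@H]2CC(=O)O)[C@H]1[C@@H](O[Si](CC)(CC)CC)[C@@H](OC(=O)/C(C)=C\C)C([Sn](C)(C)C)=C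
F4 | step 20 | stannyl acid chloride (C1 acyl chloride) | C=C1C(=O)O[C@H](C[C@@]2(C)O[C@@H]2CC(=O)Cl)[C@H]1[C@@H](O[Si](CC)(CC)CC)[C@@H](OC(=O)/C(C)=C\C)C([Sn](C)(C)C)=C
F5 | step 16 | (5R)-5-{[(2R,3R)-3-{2-[(4-methoxybenzyl)oxy]ethyl}-2-methyloxiran-2-yl]methyl}-3-[(4,4,5,5-tetramethyl-1,3,2-dioxaborolan-2-yl)methyl]furan-2(5H)-one | O=C1O[C@@H](C=C1CB2OC(C)(C)C(C)(C)O2)C[C@@]3(C)O[C@@H]3CCOCc4ccc(OC)cc4
F6 | step 8 | (2R)-1-[(2R,3R)-3-{2-[(4-methoxybenzyl)oxy]ethyl}-2-methyloxiran-2-yl]but-3-en-2-yl 2-{[(tert-butyldimethylsilyl)oxy]methyl}prop-2-enoate | C=C(CO[Si](C)(C)C(C)(C)C)C(=O)O[C@@H](C=C)C[C@@]1(C)O[C@@H]1CCOCc2ccc(OC)cc2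
F7 | step 8 | (5R)-3-{[(tert-butyldimethylsilyl)oxy]methyl}-5-{[(2R,3R)-3-{2-[(4-methoxybenzyl)oxy]ethyl}-2-methyloxiran-2-yl]methyl}furan-2(5H)-one | O=C1O[C@@H](C=C1CO[Si](C)(C)C(C)(C)C)C[C@@]2(C)O[C@@H]2CCOCc3ccc(OC)cc3
F8 | step 8 | (5R)-3-(hydroxymethyl)-5-{[(2R,3R)-3-{2-[(4-methoxybenzyl)oxy]ethyl}-2-methyloxiran-2-yl]methyl}furan-2(5H)-one | O=C1O[C@@H](C=C1CO)C[C@@]2(C)O[C@@H]2CCOCc3ccc(OC)cc3
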